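## The problem

Compound 28 is an unsymmetrical biflavonoid. A (2S)-flavanone carrying 5-hydroxy, 7-methoxy and 4′-hydroxy groups is joined through an ether oxygen on its C6 to C4′ of the B ring of a 5,7-dihydroxyflavone.

Ring A of the flavanone has one free position (C8). The other five carry the C5 hydroxyl, the C6 aryl ether, the C7 methyl ether, the C8a ring oxygen and the C4a acyl carbon. Four oxygens thus sit in four different roles, and the ether oxygen at C6 is flanked by two ortho oxygens, the worst place for a late aryl ether coupling.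

C2 is the only stereocentre, so nothing in the molecule can control it and it must be set by a catalyst. It is benzylic and β to the C4 ketone, and it is lost through retro-oxa-Michael opening to the chalcone under base or strong Lewis acid. It should therefore be set late and be followed only by neutral chemistry.

Both heterocycles derive from ortho-hydroxyaryl ketones. They must be built in an order that never leaves two enolisable aryl ketones to compete, and never exposes a chromone or the flavanone to strong base. The four phenols need masking that comes off without acid or base. The flavone is robust but absorbs strongly in the near UV, which matters for any photochemical step.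

The feature that opens the key step is the oxygen pattern of ring A: C5–O and C8a–O are meta to each other, and C6 and C7 carry adjacent oxygens. The six carbons therefore map onto a ketene carbonyl carbon (C5), the two carbons of an oxygenated alkyne (C4a, C8a), a diazo carbon (C8) and the two carbons of a dioxygenated enol ether (C7, C6).

## Retrosynthesis

**28 ⇒ 27.** The four phenols are released last by cutting four O–benzyl bonds. Benzyl is chosen because one neutral hydrogenolysis removes all four without touching the methyl ether or C2. Acid- or base-labile groups would put the flavanone at risk at the very end.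

**27 ⇒ 25 + 26.** The C2–aryl bond of the flavanone is cut, leaving the chromone 25 and the commercial boronic acid 26. The neighbouring cuts are weaker: oxa-Michael closure of a chalcone is poorly enantioselective on unactivated substrates, and an early stereocentre would have to survive the enolate chemistry that builds the flavone. The precursor has no stereocentre. The forward step needs high facial selectivity on a 5,6,7-trioxygenated chromone and must leave the flavone untouched.

**25 ⇒ 23 ⇒ 22.** The pyranone of the chromone is cut at O1–C2 and C2–C3, which leads to the ortho-hydroxyacetophenone 23 and a one-carbon amide acetal. Ring closure must use the C8a oxygen and not the C5 oxygen. So C5 is a benzyl ether and C8a is unmasked from its silyl ether (22) just before the closure.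

**22 ⇒ 21 ⇒ 20 ⇒ 19 ⇒ 18.** The C4a–C4 bond is cut next. A Fries shift of a C5 acetate would be one step shorter. It needs a Lewis acid in the presence of the aryl silyl ether and, in the order adopted here, of a benzylated flavone; both are weak points. Magnesium-mediated ortho-formylation of the free C5 phenol in 18 is specific for the one open ortho carbon (C4a) and is mild. The aldehyde 19 is benzylated (20), methylated (21) and oxidised (22). The benzannulation leaves C5 as the only free phenol, and this step depends on that.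

**18 ⇒ 17 ⇒ 15 + 16.** The flavone is cut at O1–C2 (cyclodehydration of diketone 17) and at C2–C3 (Claisen condensation). The partners are the methyl benzoate 15 and the commercial acetophenone 16. The cut is made at this early point because 16 is then the only enolisable ketone in the flask. After ring A has its own acetyl group, a crossed condensation would compete. The methyl ester of 15 is used directly as the acyl acceptor.

**15 ⇒ 9 + 12 (key step).** Ring A is cut at C7–C8, C5–C4a, C8–C8a and C5–C6, giving the diazo enone 9 and the siloxyalkyne 12. Against routes from phloroglucinol-type arenes, this cut delivers the four oxygens already in their final roles, with the hindered aryl ether set on an open chain. Both precursors are acyclic and achiral. The forward reaction must run the Wolff rearrangement cleanly on a doubly oxygenated enone and must place the siloxy carbon meta to the new hydroxyl.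

**9 ⇒ 7 ⇒ 6 ⇒ 4 + 5; 4 ⇒ 2 ⇒ 1.** The diazo ketone comes from acid 7 by acylation of a diazoalkane. Acid 7 comes from the tert-butyl ester 6. Ester 6 comes from the enol tosylate 4 and the commercial phenol 5 by vinylic substitution. Tosylate 4 comes from ester 2 by formylation and O-sulfonylation, and 2 from the acid chloride 1. The two esters are assigned so that the acid-labile one sits on the acrylate. Acid 7 can then be freed without touching the methyl benzoate that step 8 needs.

**12 ⇒ 10.** The siloxyalkyne is cut at O–Si. The ynolate comes from the commercial dibromo ester 10 by double halogen–metal exchange.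

## Roads not taken

**Alternative 1:** The flavone pyranone is cut at C2–C3 and at the C4–O bond and stored as a 3,5-diarylisoxazole. In the forward step the nitrile oxide from aldoxime A3 adds to alkyne A2 to give A1. Reductive N–O cleavage and acid closure with loss of ammonia would then give the flavone.
- Merits: the cycloaddition is regioselective and neutral, and it joins two large fragments late. Its flavone construction is milder than the enolate condensation of step 8.
- Weak points: the complete (2S)-flavanone must exist before the union. Oxime formation must then distinguish the aldehyde from the C4 ketone. Nitrile oxide generation needs a halogenating agent and base on very electron-rich rings, with C2 exposed to ring opening. Unmasking and a final Lewis-acid cleavage of the C5 methyl ether both follow the stereocentre.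
- Comparison: it does not address ring A at all. The chosen plan is harsher in the flavone step, but it runs that step before any stereocentre or second ketone exists and sets C2 in the penultimate step.

**Alternative 2:** The ether-bearing para-phenylene ring is cut at C3′–C4′ and C5′–C6′. In the forward step the aryl ethynyl ether A5 adds across C3 and C6 of methyl coumalate A6, and loss of carbon dioxide gives A4.
- Merits: the hindered diaryl ether is made without a coupling at a doubly ortho-substituted phenol. It needs no diazo compound and no light. Ring A enters as a symmetrical dimethoxy arene, so a later acylation ortho to the unveiled phenol is unambiguous. This road is probably shorter to the acetophenone stage.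
- Weak points: the ring it builds is the simplest in the molecule. A5 is a labile ynol ether of a hindered phenol. The ring A oxygens arrive as two equal methyl ethers and an aldehyde, so an oxidative aldehyde-to-phenol step and a late selective C5 demethylation next to the ketone are needed.
- Comparison: it is better in step count and in use of symmetry. The chosen plan sets against this four oxygens delivered in their final roles, a free C5 phenol that directs the C4a carbon, and no selective demethylation.

**Alternative 3:** The flavone is cut at C4–C4a, C3–C4 and O1–C2. In the forward step the iodophenol A8, a carbonyl one-carbon unit and the alkyne A9 are joined by a palladium-catalysed carbonylative coupling with amine base, giving A7.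
- Merits: the flavone forms in one convergent step and tolerates the ring A methyl ketone. This is the problem that forces the chosen plan to build the flavone before the acetyl group, so here this road is better (one step against two, no strong base).
- Weak points: A9 already contains ring A, so the oxygen differentiation is left to classical chemistry, with C5 as a methyl ether to be cleaved later. Closure to the five-membered aurone competes. The electron-rich, doubly ortho-substituted iodide is slow in oxidative addition.
- Comparison: the chosen plan sets its ring A construction and the cheap commercial ketone 16 against the better flavone step of this road.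

Key step: step 7

Assumption: the facial preference of the pyridine–oxazoline palladium catalyst with a chromone is taken to follow that known for cyclic enones, which assigns the (R)-ligand to the (2S)-flavanone. Both ligand antipodes are available, so this affects only the choice of ligand in step 16.

## Route

Step 1
Reactants: 1 methoxyacetyl chloride
Product: 2 tert-butyl methoxyacetate
Conditions: t-BuOH, pyridine, DMAP (cat.), CH2Cl2, 0 °C to rt
Reagents that add atoms: tert-butanol, CC(C)(C)O
Why: Acyl chloride esterification of a tertiary alcohol; it gives the acid-labile ester that step 4 can cleave beside a methyl benzoate.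

Step 2
Reactants: 2 tert-butyl methoxyacetate
Product: 4 tert-butyl (Z)-2-methoxy-3-(tosyloxy)prop-2-enoate, via sodium hydroxymethylene enolate 3 (not isolated)
Conditions: HCO2Et, NaH, THF, 0 °C to rt; then TsCl, THF–DMF, 0 °C to rt
Reagents that add atoms: ethyl formate, CCOC=O; p-toluenesulfonyl chloride, Cc1ccc(cc1)S(=O)(=O)Cl
Why: Crossed Claisen formylation of an ester with one enolisable site, then O-sulfonylation of the enolate to a vinylogous acyl tosylate; the alkene geometry need not be pure because step 3 converges.

Step 3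
Reactants: 4 tert-butyl (Z)-2-methoxy-3-(tosyloxy)prop-2-enoate; 5 methyl 4-hydroxybenzoate
Product: 6 tert-butyl (Z)-2-methoxy-3-[4-(methoxycarbonyl)phenoxy]prop-2-enoate
Conditions: K2CO3, DABCO (10 mol %), MeCN, rt to 40 °C
Reagents that add atoms: none
Why: Vinylic substitution by addition–elimination (oxa-Michael addition of the phenoxide, loss of tosylate) with DABCO as nucleophilic catalyst; the favoured isomer has the aryloxy group trans to the ester, which is the Z isomer needed later.

Step 4
Reactants: 6 tert-butyl (Z)-2-methoxy-3-[4-(methoxycarbonyl)phenoxy]prop-2-enoate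
Product: 7 (Z)-2-methoxy-3-[4-(methoxycarbonyl)phenoxy]prop-2-enoic acid
Conditions: CF3CO2H, CH2Cl2, 0 °C to rt
Reagents that add atoms: none
Why: Acidolysis of a tert-butyl ester with loss of isobutene; the methyl benzoate and the vinylogous carbonate are inert to anhydrous acid.

Step 5
Reactants: 7 (Z)-2-methoxy-3-[4-(methoxycarbonyl)phenoxy]prop-2-enoic acid
Product: 9 methyl 4-{[(1Z)-4-diazo-2-methoxy-3-oxobut-1-en-1-yl]oxy}benzoate, via acid chloride 8 (not isolated)
Conditions: (COCl)2, DMF (cat.), CH2Cl2, 0 °C, concentrate; then CH2N2 (3 equiv), Et2O, 0 °C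
Reagents that add atoms: diazomethane, C=[N+]=[N-]
Why: Acylation of diazomethane by an acid chloride (first stage of the Arndt–Eistert sequence); the trisubstituted, donor-substituted alkene is a poor dipolarophile, as in the known diazo ketones from 3-alkoxyacryloyl chlorides, and excess diazomethane takes up the HCl.

Step 6
Reactants: 10 ethyl dibromoacetate
Product: 12 (ethynyloxy)triisopropylsilane, via lithium ethynolate 11 (not isolated)
Conditions: t-BuLi (4 equiv), THF, −78 to 0 °C; then i-Pr3SiCl, −78 °C to rt
Reagents that add atoms: chlorotriisopropylsilane, CC(C)[Si](Cl)(C(C)C)C(C)C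
Why: Double bromine–lithium exchange on an α,α-dibromo ester gives an ester dianion that expels ethoxide to form the ynolate; the bulky silyl chloride traps it on oxygen.

Step 7
Reactants: 9 methyl 4-{[(1Z)-4-diazo-2-methoxy-3-oxobut-1-en-1-yl]oxy}benzoate; 12 (ethynyloxy)triisopropylsilane
Product: 15 methyl 4-{2-hydroxy-6-methoxy-4-[(triisopropylsilyl)oxy]phenoxy}benzoate, via vinylketene 13 (not isolated), via 4-vinylcyclobutenone 14 (not isolated)
Conditions: 12 (2.5 equiv), hν (300 nm, Pyrex), ClCH2CH2Cl, rt; then 80 °C
Reagents that add atoms: none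
Why: Light expels nitrogen from 9 and the enol ether carbon migrates (photochemical Wolff rearrangement) to give vinylketene 13. The electron-rich alkyne 12 adds to the ketene C=C in a [2+2] cycloaddition, its nucleophilic CH terminus bonding to the ketene carbonyl carbon, to give cyclobutenone 14. At 80 °C 14 opens by reversible 4π electrocyclic cleavage to a dienylketene, which closes ring A by 6π electrocyclisation and tautomerises to the phenol. The closest known reaction is the second-generation (photochemical) Danheiser benzannulation of α,β-unsaturated α′-diazo ketones with siloxyalkynes to resorcinol monosilyl ethers. No stereocentre is formed. The polarisation of the ynol ether fixes the siloxy carbon meta to the new hydroxyl, so C5 emerges as free phenol and C8a as silyl ether. The Z enol ether keeps hydrogen, not aryloxy, inside at the terminus of the 6π closure. Light of 300 nm is taken up by the diazo ketone and little by the benzoate, and excess 12 keeps the ketene from acylating the product phenol.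

Step 8
Reactants: 15 methyl 4-{2-hydroxy-6-methoxy-4-[(triisopropylsilyl)oxy]phenoxy}benzoate; 16 1-[2,4-bis(benzyloxy)-6-hydroxyphenyl]ethan-1-one
Product: 17 1-[2,4-bis(benzyloxy)-6-hydroxyphenyl]-3-(4-{2-hydroxy-6-methoxy-4-[(triisopropylsilyl)oxy]phenoxy}phenyl)propane-1,3-dione
Conditions: 16 (1.5 equiv), LiN(SiMe3)2 (5 equiv), THF, −78 °C; then 15, −78 °C to 40 °C; aq. NH4Cl
Reagents that add atoms: none
Why: Claisen condensation of the dianion of an ortho-hydroxyacetophenone with a methyl benzoate; 16 is the only enolisable ketone present and the excess base covers the phenol of 15 and the acidic diketone.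

Step 9
Reactants: 17 1-[2,4-bis(benzyloxy)-6-hydroxyphenyl]-3-(4-{2-hydroxy-6-methoxy-4-[(triisopropylsilyl)oxy]phenoxy}phenyl)propane-1,3-dione
Product: 18 5,7-bis(benzyloxy)-2-(4-{2-hydroxy-6-methoxy-4-[(triisopropylsilyl)oxy]phenoxy}phenyl)-4H-chromen-4-one
Conditions: TsOH·H2O (10 mol %), toluene, 80 °C
Reagents that add atoms: none
Why: Acid-catalysed cyclodehydration of an ortho-hydroxyaryl 1,3-diketone (closing stage of the Baker–Venkataraman flavone synthesis); mild anhydrous acid spares the aryl silyl ether and the benzyl ethers.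

Step 10
Reactants: 18 5,7-bis(benzyloxy)-2-(4-{2-hydroxy-6-methoxy-4-[(triisopropylsilyl)oxy]phenoxy}phenyl)-4H-chromen-4-one
Product: 19 3-{4-[5,7-bis(benzyloxy)-4-oxo-4H-chromen-2-yl]phenoxy}-2-hydroxy-4-methoxy-6-[(triisopropylsilyl)oxy]benzaldehyde
Conditions: MgCl2, Et3N, (CH2O)n, MeCN, reflux
Reagents that add atoms: paraformaldehyde (as formaldehyde), C=O
Why: Casnati–Skattebøl ortho-formylation: the magnesium phenoxide delivers formaldehyde to the one free ortho carbon (C4a) and a second formaldehyde oxidises the hydroxymethyl group by hydride transfer; rings without a free phenol do not react.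

Step 11
Reactants: 19 3-{4-[5,7-bis(benzyloxy)-4-oxo-4H-chromen-2-yl]phenoxy}-2-hydroxy-4-methoxy-6-[(triisopropylsilyl)oxy]benzaldehyde
Product: 20 2-(benzyloxy)-3-{4-[5,7-bis(benzyloxy)-4-oxo-4H-chromen-2-yl]phenoxy}-4-methoxy-6-[(triisopropylsilyl)oxy]benzaldehyde
Conditions: BnBr, K2CO3 (anhydrous), acetone, 50 °C
Reagents that add atoms: benzyl bromide, BrCc1ccccc1
Why: Williamson etherification of the salicylaldehyde hydroxyl; anhydrous carbonate in acetone leaves the hindered aryl silyl ether in place, so C5 and C8a stay distinguished.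

Step 12
Reactants: 20 2-(benzyloxy)-3-{4-[5,7-bis(benzyloxy)-4-oxo-4H-chromen-2-yl]phenoxy}-4-methoxy-6-[(triisopropylsilyl)oxy]benzaldehyde
Product: 21 5,7-bis(benzyloxy)-2-(4-{2-(benzyloxy)-3-(1-hydroxyethyl)-6-methoxy-4-[(triisopropylsilyl)oxy]phenoxy}phenyl)-4H-chromen-4-one (racemic carbinol)
Conditions: MeMgBr (1.2 equiv), THF, −78 °C; aq. NH4Cl
Reagents that add atoms: methylmagnesium bromide, C[Mg]Br
Why: Grignard addition to the aldehyde at low temperature, where the vinylogous ester carbonyl of the flavone does not compete; the carbinol centre forms as a racemate and is erased in step 13.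

Step 13
Reactants: 21 5,7-bis(benzyloxy)-2-(4-{2-(benzyloxy)-3-(1-hydroxyethyl)-6-methoxy-4-[(triisopropylsilyl)oxy]phenoxy}phenyl)-4H-chromen-4-one
Product: 22 2-(4-{3-acetyl-2-(benzyloxy)-6-methoxy-4-[(triisopropylsilyl)oxy]phenoxy}phenyl)-5,7-bis(benzyloxy)-4H-chromen-4-one
Conditions: Dess–Martin periodinane, CH2Cl2, 0 °C to rt
Reagents that add atoms: none
Why: Dess–Martin oxidation of a benzylic secondary alcohol to the aryl methyl ketone under neutral conditions.

Step 14
Reactants: 22 2-(4-{3-acetyl-2-(benzyloxy)-6-methoxy-4-[(triisopropylsilyl)oxy]phenoxy}phenyl)-5,7-bis(benzyloxy)-4H-chromen-4-one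
Product: 23 2-{4-[3-acetyl-2-(benzyloxy)-4-hydroxy-6-methoxyphenoxy]phenyl}-5,7-bis(benzyloxy)-4H-chromen-4-one
Conditions: Bu4NF, AcOH, THF, 0 °C
Reagents that add atoms: none
Why: Fluoride cleavage of the aryl silyl ether, buffered with acetic acid so that no free phenoxide condenses with the ketone.

Step 15
Reactants: 23 2-{4-[3-acetyl-2-(benzyloxy)-4-hydroxy-6-methoxyphenoxy]phenyl}-5,7-bis(benzyloxy)-4H-chromen-4-one
Product: 25 5-(benzyloxy)-6-{4-[5,7-bis(benzyloxy)-4-oxo-4H-chromen-2-yl]phenoxy}-7-methoxy-4H-chromen-4-one, via enaminone 24 (not isolated)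
Conditions: Me2NCH(OMe)2, toluene, 100 °C; then conc. HCl, CH2Cl2, rt
Reagents that add atoms: N,N-dimethylformamide dimethyl acetal, COC(OC)N(C)C
Why: Condensation of the methyl ketone with the amide acetal gives the enaminone, and acid then closes the pyranone by addition–elimination with loss of dimethylamine; only the C8a hydroxyl is free, so the ring closes on the correct oxygen.

Step 16
Reactants: 25 5-(benzyloxy)-6-{4-[5,7-bis(benzyloxy)-4-oxo-4H-chromen-2-yl]phenoxy}-7-methoxy-4H-chromen-4-one; 26 4-(benzyloxy)phenylboronic acid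
Product: 27 (2S)-5-(benzyloxy)-2-[4-(benzyloxy)phenyl]-6-{4-[5,7-bis(benzyloxy)-4-oxo-4H-chromen-2-yl]phenoxy}-7-methoxy-2,3-dihydro-4H-chromen-4-one
Conditions: 26 (2 equiv), Pd(OCOCF3)2 (10 mol %), (R)-t-BuPyOX (12 mol %), NH4PF6 (30 mol %), H2O (5 equiv), ClCH2CH2Cl, 60 °C
Reagents that add atoms: none
Why: Enantioselective conjugate addition of an arylboronic acid to a chromone under cationic divalent palladium: transmetalation, face-selective insertion of C2=C3 into the aryl–palladium bond, and protonolysis of the palladium enolate. C2 is set by the pyridine–oxazoline ligand, whose tert-butyl group blocks one face; the base-free medium keeps the flavanone closed and the 2-substituted flavone does not react.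

Step 17
Reactants: 27 (2S)-5-(benzyloxy)-2-[4-(benzyloxy)phenyl]-6-{4-[5,7-bis(benzyloxy)-4-oxo-4H-chromen-2-yl]phenoxy}-7-methoxy-2,3-dihydro-4H-chromen-4-one
Product: 28 (2S)-6-[4-(5,7-dihydroxy-4-oxo-4H-chromen-2-yl)phenoxy]-5-hydroxy-2-(4-hydroxyphenyl)-7-methoxy-2,3-dihydro-4H-chromen-4-one
Conditions: H2 (1 atm), Pd/C (10 %), EtOAc–MeOH, rt, stopped when debenzylation is complete
Reagents that add atoms: none
Why: Hydrogenolysis of four aryl benzyl ethers under neutral conditions, which leaves the methyl ether and the C2 configuration untouched.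

## Compound list

1 | methoxyacetyl chloride | COCC(=O)Cl | starting material
2 | tert-butyl methoxyacetate | COCC(=O)OC(C)(C)C | intermediate
3 | sodium 3-tert-butoxy-2-methoxy-3-oxoprop-1-en-1-olate (geometry not fixed) | [Na+].[O-]C=C(OC)C(=O)OC(C)(C)C | intermediate (not isolated)
4 | tert-butyl (Z)-2-methoxy-3-(tosyloxy)prop-2-enoate | Cc1ccc(cc1)S(=O)(=O)O/C=C(\OC)C(=O)OC(C)(C)C | intermediate
5 | methyl 4-hydroxybenzoate | COC(=O)c1ccc(O)cc1 | starting material
6 | tert-butyl (Z)-2-methoxy-3-[4-(methoxycarbonyl)phenoxy]prop-2-enoate | COC(=O)c1ccc(O/C=C(\OC)C(=O)OC(C)(C)C)cc1 | intermediate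
7 | (Z)-2-methoxy-3-[4-(methoxycarbonyl)phenoxy]prop-2-enoic acid | COC(=O)c1ccc(O/C=C(\OC)C(=O)O)cc1 | intermediate
8 | methyl 4-{[(1Z)-3-chloro-2-methoxy-3-oxoprop-1-en-1-yl]oxy}benzoate | COC(=O)c1ccc(O/C=C(\OC)C(=O)Cl)cc1 | intermediate (not isolated)
9 | methyl 4-{[(1Z)-4-diazo-2-methoxy-3-oxobut-1-en-1-yl]oxy}benzoate | COC(=O)c1ccc(O/C=C(\OC)C(=O)C=[N+]=[N-])cc1 | intermediate
10 | ethyl dibromoacetate | CCOC(=O)C(Br)Br | starting material
11 | lithium ethynolate | [Li+].[O-]C#C | intermediate (not isolated)
12 | (ethynyloxy)triisopropylsilane | C#CO[Si](C(C)C)(C(C)C)C(C)C | intermediate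
13 | methyl 4-{[(1Z)-2-methoxy-4-oxobuta-1,3-dien-1-yl]oxy}benzoate | COC(=O)c1ccc(O/C=C(\OC)C=C=O)cc1 | intermediate (not isolated)
14 | methyl 4-({(1Z)-2-methoxy-2-[4-oxo-2-(triisopropylsilyloxy)cyclobut-2-en-1-yl]ethenyl}oxy)benzoate (racemic) | COC(=O)c1ccc(O/C=C(\OC)C2C(=CC2=O)O[Si](C(C)C)(C(C)C)C(C)C)cc1 | intermediate (not isolated)
15 | methyl 4-{2-hydroxy-6-methoxy-4-[(triisopropylsilyl)oxy]phenoxy}benzoate | COC(=O)c1ccc(Oc2c(O)cc(O[Si](C(C)C)(C(C)C)C(C)C)cc2OC)cc1 | intermediate
16 | 1-[2,4-bis(benzyloxy)-6-hydroxyphenyl]ethan-1-one | CC(=O)c1c(O)cc(OCc2ccccc2)cc1OCc1ccccc1 | starting material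
17 | 1-[2,4-bis(benzyloxy)-6-hydroxyphenyl]-3-(4-{2-hydroxy-6-methoxy-4-[(triisopropylsilyl)oxy]phenoxy}phenyl)propane-1,3-dione | O=C(CC(=O)c1ccc(Oc2c(O)cc(O[Si](C(C)C)(C(C)C)C(C)C)cc2OC)cc1)c1c(O)cc(OCc2ccccc2)cc1OCc1ccccc1 | intermediate
18 | 5,7-bis(benzyloxy)-2-(4-{2-hydroxy-6-methoxy-4-[(triisopropylsilyl)oxy]phenoxy}phenyl)-4H-chromen-4-one | COc1cc(O[Si](C(C)C)(C(C)C)C(C)C)cc(O)c1Oc1ccc(cc1)-c1cc(=O)c2c(OCc3ccccc3)cc(OCc3ccccc3)cc2o1 | intermediate
19 | 3-{4-[5,7-bis(benzyloxy)-4-oxo-4H-chromen-2-yl]phenoxy}-2-hydroxy-4-methoxy-6-[(triisopropylsilyl)oxy]benzaldehyde | COc1cc(O[Si](C(C)C)(C(C)C)C(C)C)c(C=O)c(O)c1Oc1ccc(cc1)-c1cc(=O)c2c(OCc3ccccc3)cc(OCc3ccccc3)cc2o1 | intermediate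
20 | 2-(benzyloxy)-3-{4-[5,7-bis(benzyloxy)-4-oxo-4H-chromen-2-yl]phenoxy}-4-methoxy-6-[(triisopropylsilyl)oxy]benzaldehyde | COc1cc(O[Si](C(C)C)(C(C)C)C(C)C)c(C=O)c(OCc2ccccc2)c1Oc1ccc(cc1)-c1cc(=O)c2c(OCc3ccccc3)cc(OCc3ccccc3)cc2o1 | intermediate
21 | 5,7-bis(benzyloxy)-2-(4-{2-(benzyloxy)-3-(1-hydroxyethyl)-6-methoxy-4-[(triisopropylsilyl)oxy]phenoxy}phenyl)-4H-chromen-4-one (racemic) | COc1cc(O[Si](C(C)C)(C(C)C)C(C)C)c(C(C)O)c(OCc2ccccc2)c1Oc1ccc(cc1)-c1cc(=O)c2c(OCc3ccccc3)cc(OCc3ccccc3)cc2o1 | intermediate
22 | 2-(4-{3-acetyl-2-(benzyloxy)-6-methoxy-4-[(triisopropylsilyl)oxy]phenoxy}phenyl)-5,7-bis(benzyloxy)-4H-chromen-4-one | COc1cc(O[Si](C(C)C)(C(C)C)C(C)C)c(C(C)=O)c(OCc2ccccc2)c1Oc1ccc(cc1)-c1cc(=O)c2c(OCc3ccccc3)cc(OCc3ccccc3)cc2o1 | intermediate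
23 | 2-{4-[3-acetyl-2-(benzyloxy)-4-hydroxy-6-methoxyphenoxy]phenyl}-5,7-bis(benzyloxy)-4H-chromen-4-one | COc1cc(O)c(C(C)=O)c(OCc2ccccc2)c1Oc1ccc(cc1)-c1cc(=O)c2c(OCc3ccccc3)cc(OCc3ccccc3)cc2o1 | intermediate
24 | 5,7-bis(benzyloxy)-2-[4-(2-(benzyloxy)-3-[(2E)-3-(dimethylamino)prop-2-enoyl]-4-hydroxy-6-methoxyphenoxy)phenyl]-4H-chromen-4-one | COc1cc(O)c(C(=O)/C=C/N(C)C)c(OCc2ccccc2)c1Oc1ccc(cc1)-c1cc(=O)c2c(OCc3ccccc3)cc(OCc3ccccc3)cc2o1 | intermediate (not isolated)
25 | 5-(benzyloxy)-6-{4-[5,7-bis(benzyloxy)-4-oxo-4H-chromen-2-yl]phenoxy}-7-methoxy-4H-chromen-4-one | COc1cc2occc(=O)c2c(OCc2ccccc2)c1Oc1ccc(cc1)-c1cc(=O)c2c(OCc3ccccc3)cc(OCc3ccccc3)cc2o1 | intermediate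
26 | 4-(benzyloxy)phenylboronic acid | OB(O)c1ccc(OCc2ccccc2)cc1 | starting material
27 | (2S)-5-(benzyloxy)-2-[4-(benzyloxy)phenyl]-6-{4-[5,7-bis(benzyloxy)-4-oxo-4H-chromen-2-yl]phenoxy}-7-methoxy-2,3-dihydro-4H-chromen-4-one | COc1cc2c(c(OCc3ccccc3)c1Oc1ccc(-c3cc(=O)c4c(OCc5ccccc5)cc(OCc5ccccc5)cc4o3)cc1)C(=O)C[C@@H](c1ccc(OCc3ccccc3)cc1)O2 | intermediate
28 | (2S)-6-[4-(5,7-dihydroxy-4-oxo-4H-chromen-2-yl)phenoxy]-5-hydroxy-2-(4-hydroxyphenyl)-7-methoxy-2,3-dihydro-4H-chromen-4-one | COc1cc2c(c(O)c1Oc1ccc(-c3cc(=O)c4c(O)cc(O)cc4o3)cc1)C(=O)C[C@@H](c1ccc(O)cc1)O2 | target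

## Step count and least certain steps

Total step count: 17. Longest linear sequence: 16 steps (steps 1–5 and 7–17); step 6 is a one-step side branch.

**Step 7 (key step).**
- Risk: the excited diazo ketone or its carbene may leave the Wolff pathway. The donor-substituted vinylketene may oligomerise or acylate the product phenol before the alkyne traps it. Light-induced isomerisation of the enol ether would slow the 6π closure.
- Fallback: it sets out from 5 and returns at 15, reaching the same vinylketene 13 thermally. Phenol 5 is alkylated with bromoacetic acid (NaH, DMF) to [4-(methoxycarbonyl)phenoxy]acetic acid F1. SOCl2 gives [4-(methoxycarbonyl)phenoxy]acetyl chloride F2. Dehydrochlorination with Et3N in the presence of methoxyacetylene F3 (from chloroacetaldehyde dimethyl acetal and NaNH2) gives, by ketene–alkyne [2+2] cycloaddition, methyl 4-[(2-methoxy-4-oxocyclobut-2-en-1-yl)oxy]benzoate F4. Heating F4 with 12 in toluene at 80–110 °C opens the cyclobutenone and the cascade of step 7 follows without light.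

**Step 6.**
- Risk: the unhindered carbon of the parent ynolate may be silylated in competition with oxygen, giving a silylketene. Excess alkyllithium may metalate the ynolate further.
- Fallback: it sets out from 9 and returns at 15, using a carbon-blocked alkyne. Lithiated (trimethylsilyl)acetylene is oxidised with LiOO-t-Bu to the silylynolate and silylated on oxygen with i-Pr3SiOSO2CF3 to triisopropyl{[(trimethylsilyl)ethynyl]oxy}silane F5. Under the conditions of step 7, 9 and F5 give methyl 4-{2-hydroxy-6-methoxy-3-(trimethylsilyl)-4-[(triisopropylsilyl)oxy]phenoxy}benzoate F6. CF3CO2H in CH2Cl2 removes the aryl silicon group by ipso-protodesilylation.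

**Step 3.**
- Risk: the phenoxide may attack sulfur (sulfonyl transfer). The α-methoxy group may make conjugate addition too slow.
- Fallback: it sets out from 2 and returns at 6. The enolate 3 is made as in step 2 and treated with (COCl)2 and catalytic DMF instead of TsCl, giving tert-butyl (Z)-3-chloro-2-methoxyprop-2-enoate F7. The phenoxide of 5 (K2CO3, DABCO, MeCN) then displaces chloride by the same addition–elimination, with no sulfur centre to attack.

**Step 16.**
- Risk: the hindered, electron-rich chromone may insert slowly. The electron-rich boronic acid may protodeboronate. Facial selectivity may be insufficient or of the opposite sense.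
- Fallback: it sets out from 23 and returns at 27. Claisen–Schmidt condensation of 23 with 4-(benzyloxy)benzaldehyde (KOH, EtOH–THF) gives (2E)-1-[2-(benzyloxy)-3-{4-[5,7-bis(benzyloxy)-4-oxo-4H-chromen-2-yl]phenoxy}-6-hydroxy-4-methoxyphenyl]-3-[4-(benzyloxy)phenyl]prop-2-en-1-one F8. NaOAc in refluxing EtOH closes it to the racemic flavanone F9. Chromatography on a chiral stationary phase gives the (2S)-enantiomer, and the antipode is re-equilibrated with base and recycled.

**Step 17.**
- Risk: over-reduction, by hydrogenolysis of the benzylic C2–O1 bond or by saturation of the flavone C2=C3 bond.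
- Fallback: it sets out from 27 and returns at 28 with no new compound. The benzyl ethers are cleaved with BCl3 and pentamethylbenzene in CH2Cl2 at −78 °C, where the C7 methyl ether survives.

## Further compounds

F1 | step 7 | [4-(methoxycarbonyl)phenoxy]acetic acid | COC(=O)c1ccc(OCC(=O)O)cc1
F2 | step 7 | [4-(methoxycarbonyl)phenoxy]acetyl chloride | COC(=O)c1ccc(OCC(=O)Cl)cc1
F3 | step 7 | methoxyacetylene | COC#C
F4 | step 7 | methyl 4-[(2-methoxy-4-oxocyclobut-2-en-1-yl)oxy]benzoate (racemic) | COC(=O)c1ccc(OC2C(OC)=CC2=O)cc1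
F5 | step 6 | triisopropyl{[(trimethylsilyl)ethynyl]oxy}silane | C[Si](C)(C)C#CO[Si](C(C)C)(C(C)C)C(C)C
F6 | step 6 | methyl 4-{2-hydroxy-6-methoxy-3-(trimethylsilyl)-4-[(triisopropylsilyl)oxy]phenoxy}benzoate | COC(=O)c1ccc(Oc2c(O)c([Si](C)(C)C)c(O[Si](C(C)C)(C(C)C)C(C)C)cc2OC)cc1
F7 | step 3 | tert-butyl (Z)-3-chloro-2-methoxyprop-2-enoate | Cl/C=C(\OC)C(=O)OC(C)(C)C
F8 | step 16 | (2E)-1-[2-(benzyloxy)-3-{4-[5,7-bis(benzyloxy)-4-oxo-4H-chromen-2-yl]phenoxy}-6-hydroxy-4-methoxyphenyl]-3-[4-(benzyloxy)phenyl]prop-2-en-1-one | COc1cc(O)c(C(=O)/C=C/c2ccc(OCc3ccccc3)cc2)c(OCc2ccccc2)c1Oc1ccc(cc1)-c1cc(=O)c2c(OCc3ccccc3)cc(OCc3ccccc3)cc2o1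
F9 | step 16 | racemic 5-(benzyloxy)-2-[4-(benzyloxy)phenyl]-6-{4-[5,7-bis(benzyloxy)-4-oxo-4H-chromen-2-yl]phenoxy}-7-methoxy-2,3-dihydro-4H-chromen-4-one | COc1cc2c(c(OCc3ccccc3)c1Oc1ccc(-c3cc(=O)c4c(OCc5ccccc5)cc(OCc5ccccc5)cc4o3)cc1)C(=O)CC(c1ccc(OCc3ccccc3)cc1)O2
F0 | step 17 | none | none
A1 | alternative 1 | (2S)-2-[4-(benzyloxy)phenyl]-5,7-dimethoxy-6-(4-{5-[2,4,6-tris(benzyloxy)phenyl]-1,2-oxazol-3-yl}phenoxy)-2,3-dihydro-4H-chromen-4-one | COc1cc2c(c(OC)c1Oc1ccc(-c3cc(-c4c(OCc5ccccc5)cc(OCc5ccccc5)cc4OCc4ccccc4)on3)cc1)C(=O)C[C@@H](c1ccc(OCc3ccccc3)cc1)O2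
A2 | alternative 1 | 1,3,5-tris(benzyloxy)-2-ethynylbenzene | C#Cc1c(OCc2ccccc2)cc(OCc2ccccc2)cc1OCc1ccccc1
A3 | alternative 1 | 4-({(2S)-2-[4-(benzyloxy)phenyl]-5,7-dimethoxy-4-oxo-3,4-dihydro-2H-chromen-6-yl}oxy)benzaldehyde (E)-oxime | COc1cc2c(c(OC)c1Oc1ccc(/C=N/O)cc1)C(=O)C[C@@H](c1ccc(OCc3ccccc3)cc1)O2
A4 | alternative 2 | methyl 4-[4-(1,3-dioxolan-2-yl)-2,6-dimethoxyphenoxy]benzoate | COC(=O)c1ccc(Oc2c(OC)cc(C3OCCO3)cc2OC)cc1
A5 | alternative 2 | 2-[4-(ethynyloxy)-3,5-dimethoxyphenyl]-1,3-dioxolane | C#COc1c(OC)cc(cc1OC)C1OCCO1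
A6 | alternative 2 | methyl coumalate (methyl 2-oxo-2H-pyran-5-carboxylate) | COC(=O)c1ccc(=O)oc1
A7 | alternative 3 | 1-[3-{4-[5,7-bis(benzyloxy)-4-oxo-4H-chromen-2-yl]phenoxy}-2,4-dimethoxy-6-(methoxymethoxy)phenyl]ethan-1-one | CC(=O)c1c(OCOC)cc(OC)c(Oc2ccc(-c3cc(=O)c4c(OCc5ccccc5)cc(OCc5ccccc5)cc4o3)cc2)c1OC
A8 | alternative 3 | 3,5-bis(benzyloxy)-2-iodophenol | Oc1cc(OCc2ccccc2)cc(OCc2ccccc2)c1I
A9 | alternative 3 | 1-[3-(4-ethynylphenoxy)-2,4-dimethoxy-6-(methoxymethoxy)phenyl]ethan-1-one | CC(=O)c1c(OCOC)cc(OC)c(Oc2ccc(C#C)cc2)c1OC
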